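## Retrosynthetic overview

1. The target comes from its bis-TIPS ether, so the two phenols are released last with buffered fluoride.
2. Three bonds of the spiro core are cut together: C2=C3 (aldol condensation), C4–C5 (aldol) and O–CH2 (halohydrin closure). This gives ArCH(OMe)C(O)CH2OMe (C5–C1–C2, a double nucleophile) and ArC(O)C(O)CH2Br (C3–C4–CH2, a triple electrophile).
3. Ring order in that one flask: the oxirane forms first and locks both quaternary stereocentres inside a chiral ammonium ion pair, then the cyclopentenone closes.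
4. The dimethoxy ketone comes from Pd α-arylation of 1,3-dimethoxyacetone with silylated 4-bromophenol.
5. The bromodiketone comes from 4'-hydroxypropiophenone by silylation, Riley oxidation and α-bromination.

Locants used in the text are those of the cyclopentenone: C1 (C=O), C2 (OMe), C3 (aryl), C4 (spiro), C5 (OMe, aryl). TIPS = Si(iPr)3.

In the target the epoxide O is cis to the C5 aryl group and the epoxide CH2 is cis to the C5 OMe. Both centres are R.

Assumption: precedent does not predict which way the ammonium salt in step 7 induces. The cinchonine- and cinchonidine-derived salts behave as pseudo-enantiomers, so the one that gives (3R,4R)-13 (checked by X-ray or ECD) is used. It is written here as the cinchoninium salt.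

## Route

Step 1
Reactants: 1 4-bromophenol
Product: 2 (4-bromophenoxy)triisopropylsilane
Conditions: TIPSCl (1.1 equiv), imidazole (2 equiv), DMF, rt
Reagents that add atoms: chlorotriisopropylsilane, CC(C)[Si](Cl)(C(C)C)C(C)C
Why: Imidazole-promoted phenol O-silylation, with TIPS chosen because aryl TIPS ethers survive the phosphate and hydroxide bases used later yet fall to fluoride.

Step 2
Reactants: 3 1,3-dimethoxypropan-2-ol
Product: 4 1,3-dimethoxypropan-2-one
Conditions: TEMPO (1 mol %), KBr (10 mol %), aq NaOCl (1.1 equiv, pH 9), CH2Cl2, 0 °C; salt out, extract, distil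
Reagents that add atoms: none
Why: Anelli (TEMPO/bleach) oxidation of an unhindered secondary alcohol whose only other groups are inert methyl ethers.

Step 3
Reactants: 2 (4-bromophenoxy)triisopropylsilane; 4 1,3-dimethoxypropan-2-one (2 equiv)
Product: 5 rac-1,3-dimethoxy-1-[4-(triisopropylsilyloxy)phenyl]propan-2-one
Conditions: Pd2(dba)3 (1 mol %), Xantphos (2.4 mol %), K3PO4 (2.3 equiv), toluene, 80 °C
Reagents that add atoms: none
Why: Buchwald–Hartwig–Miura ketone α-arylation of a symmetrical ketone gives one regioisomer, excess ketone and the hindered product enolate stop a second arylation, and the racemic centre does not matter because it is erased on enolisation in step 7.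

Step 4
Reactants: 6 4'-hydroxypropiophenone
Product: 7 1-[4-(triisopropylsilyloxy)phenyl]propan-1-one
Conditions: TIPSCl (1.1 equiv), imidazole (2 equiv), DMF, rt
Reagents that add atoms: chlorotriisopropylsilane, CC(C)[Si](Cl)(C(C)C)C(C)C
Why: The same imidazole-promoted O-silylation, which also prevents phenoxide formation that would deactivate this aryl ketone in step 7.

Step 5
Reactants: 7 1-[4-(triisopropylsilyloxy)phenyl]propan-1-one
Product: 8 1-[4-(triisopropylsilyloxy)phenyl]propane-1,2-dione
Conditions: SeO2 (1.2 equiv), 1,4-dioxane/H2O 20:1, reflux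
Reagents that add atoms: selenium dioxide, O=[Se]=O
Why: Riley oxidation of the only enolisable CH2 of a propiophenone to the 1,2-diketone, under conditions the acid-robust aryl TIPS ether tolerates.

Step 6
Reactants: 8 1-[4-(triisopropylsilyloxy)phenyl]propane-1,2-dione
Product: 9 3-bromo-1-[4-(triisopropylsilyloxy)phenyl]propane-1,2-dione
Conditions: CuBr2 (2.1 equiv), EtOAc/CHCl3 1:1, reflux; short silica plug, use at once
Reagents that add atoms: copper(II) bromide, Br[Cu]Br
Why: Heterogeneous CuBr2 α-bromination attacks the single enolisable CH3 through its enol and, unlike free Br2, leaves oxygenated arene rings alone.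

Step 7
Reactants: 5 rac-1,3-dimethoxy-1-[4-(triisopropylsilyloxy)phenyl]propan-2-one (1.3 equiv); 9 3-bromo-1-[4-(triisopropylsilyloxy)phenyl]propane-1,2-dione
Product: 13 (3R,4R)-4,6-dimethoxy-4,7-bis[4-(triisopropylsilyloxy)phenyl]-1-oxaspiro[2.4]hept-6-en-5-one, via bromohydrin 10 (not isolated), via epoxy diketone 11 (not isolated), via cyclic ketol 12 (not isolated)
Conditions: N-[4-(trifluoromethyl)benzyl]cinchoninium bromide (10 mol %), CsOH·H2O (3 equiv), toluene, Ar, −40 °C, 9 added by syringe pump over 4 h; then 20 °C, 6 h, same flask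
Reagents that add atoms: none
Why: Proposed new method: the benzylic C5–H of 5 is about 5 pK units more acidic than C2–H, so essentially only the C5 enolate is present, and as a chiral ammonium ion pair it adds reversibly to the non-conjugated, more electrophilic carbonyl of 9, which the catalyst OH holds by hydrogen bonding and which slow addition keeps dilute to suppress its self-condensation; the favoured aldolate 10 places the aroyl group between the acyl group and OMe, CH2Br between OMe and aryl, and O− between aryl and acyl, which corresponds to O cis to the C5 aryl and CH2 cis to OMe in the ring, and its irreversible 3-exo-tet closure to 11 locks both quaternary centres while mismatched aldolates revert by retro-aldol; the C2 enolate of 1,4-diketone 11 then adds to the aryl ketone, helped by the Thorpe–Ingold effect of two adjacent quaternary carbons, and ketol 12 loses water by E1cB to give 13, which has no acidic hydrogen and is therefore the sink of the cascade; the closest known reaction types are carbonyl attack of enolates on α-halo ketones followed by halohydrin closure (Darzens-type, interrupted Feist–Bénary with bromopyruvates), cinchona phase-transfer asymmetric Darzens reactions, and the base-mediated benzil plus ketone condensation to 4-hydroxycyclopent-2-enones.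

Step 8
Reactants: 13 (3R,4R)-4,6-dimethoxy-4,7-bis[4-(triisopropylsilyloxy)phenyl]-1-oxaspiro[2.4]hept-6-en-5-one
Product: 14 (3R,4R)-4,7-bis(4-hydroxyphenyl)-4,6-dimethoxy-1-oxaspiro[2.4]hept-6-en-5-one (target)
Conditions: TBAF (2.2 equiv), AcOH (2.4 equiv), THF, 0 °C, 30 min; recrystallise to raise ee
Reagents that add atoms: none
Why: Fluoride cleavage of aryl silyl ethers, where the AcOH buffer keeps the phenols protonated so that neither phenoxide-driven loss of the C5 OMe (a p-quinone methide that would racemise C5) nor epoxide opening occurs, and no stereocentre is touched.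

## Compound list

1 | 4-bromophenol | Oc1ccc(Br)cc1 | starting material
2 | (4-bromophenoxy)triisopropylsilane | CC(C)[Si](Oc1ccc(Br)cc1)(C(C)C)C(C)C | intermediate
3 | 1,3-dimethoxypropan-2-ol | COCC(O)COC | starting material
4 | 1,3-dimethoxypropan-2-one | COCC(=O)COC | intermediate
5 | rac-1,3-dimethoxy-1-[4-(triisopropylsilyloxy)phenyl]propan-2-one | COCC(=O)C(OC)c1ccc(O[Si](C(C)C)(C(C)C)C(C)C)cc1 | intermediate
6 | 4'-hydroxypropiophenone | CCC(=O)c1ccc(O)cc1 | starting material
7 | 1-[4-(triisopropylsilyloxy)phenyl]propan-1-one | CCC(=O)c1ccc(O[Si](C(C)C)(C(C)C)C(C)C)cc1 | intermediate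
8 | 1-[4-(triisopropylsilyloxy)phenyl]propane-1,2-dione | CC(=O)C(=O)c1ccc(O[Si](C(C)C)(C(C)C)C(C)C)cc1 | intermediate
9 | 3-bromo-1-[4-(triisopropylsilyloxy)phenyl]propane-1,2-dione | BrCC(=O)C(=O)c1ccc(O[Si](C(C)C)(C(C)C)C(C)C)cc1 | intermediate
10 | (2R,3R)-2-(bromomethyl)-2-hydroxy-3,5-dimethoxy-1,3-bis[4-(triisopropylsilyloxy)phenyl]pentane-1,4-dione | O=C(c1ccc(O[Si](C(C)C)(C(C)C)C(C)C)cc1)[C@@](O)(CBr)[C@](OC)(c1ccc(O[Si](C(C)C)(C(C)C)C(C)C)cc1)C(=O)COC | intermediate
11 | (1R)-1,3-dimethoxy-1-{(2R)-2-[4-(triisopropylsilyloxy)benzoyl]oxiran-2-yl}-1-[4-(triisopropylsilyloxy)phenyl]propan-2-one | O=C(c1ccc(O[Si](C(C)C)(C(C)C)C(C)C)cc1)[C@@]1(CO1)[C@](OC)(c1ccc(O[Si](C(C)C)(C(C)C)C(C)C)cc1)C(=O)COC | intermediate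
12 | (3S,4R)-7-hydroxy-4,6-dimethoxy-4,7-bis[4-(triisopropylsilyloxy)phenyl]-1-oxaspiro[2.4]heptan-5-one, a C6/C7 epimer mixture (same geometry at C3 as in 13; the descriptor changes only through CIP ranking) | COC1C(O)(c2ccc(O[Si](C(C)C)(C(C)C)C(C)C)cc2)[C@@]3(CO3)[C@](OC)(c2ccc(O[Si](C(C)C)(C(C)C)C(C)C)cc2)C1=O | intermediate
13 | (3R,4R)-4,6-dimethoxy-4,7-bis[4-(triisopropylsilyloxy)phenyl]-1-oxaspiro[2.4]hept-6-en-5-one | COC1=C(c2ccc(O[Si](C(C)C)(C(C)C)C(C)C)cc2)[C@@]3(CO3)[C@](OC)(c2ccc(O[Si](C(C)C)(C(C)C)C(C)C)cc2)C1=O | intermediate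
14 | (3R,4R)-4,7-bis(4-hydroxyphenyl)-4,6-dimethoxy-1-oxaspiro[2.4]hept-6-en-5-one | COC1=C(c2ccc(O)cc2)[C@@]2(CO2)[C@](OC)(c2ccc(O)cc2)C1=O | target

## Step count and risks

Total step count: 8 (steps 1–3 and 4–6 are two parallel branches).
Longest linear sequence: 5 steps (6 → 7 → 8 → 9 → 13 → 14).

**Step 7 (highest risk).** The possible failures are:
- C- or O-alkylation of the enolate at CH2Br.
- Self-condensation of 9.
- Attack by the minor C2 enolate.
- Payne-type scrambling at the ketol stage.
- Low dr or ee.

The fallback sets out from 5 and 9 and rejoins the route at 10. Ketone 5 is silylated under equilibrating conditions (TMSOTf, Et3N, CH2Cl2, 0 °C) to the conjugated (E)-trimethylsilyl enol ether F1, which fixes the nucleophilic site at C5. A Cu(II)–tert-butyl-bis(oxazoline) Lewis acid (10 mol %, CH2Cl2, −78 °C, ligand antipode chosen as for the ammonium salt) binds 9 as a five-membered chelate. F1 then adds in a Mukaiyama aldol reaction to the non-conjugated carbonyl, with no base present, to give the O-silylated bromohydrin F2. Citric acid in MeOH removes the TMS group and gives 10 as an isolated compound. Bu4NBr/CsOH·H2O in toluene then closes both rings as in the second half of step 7.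

**Step 3.** The chelating α-alkoxy enolate may poison Pd, or 4 may self-condense. The fallback sets out from 2 and rejoins at 5.
- Mg in THF converts 2 into 4-(triisopropylsilyloxy)phenylmagnesium bromide F3.
- CuI (10 mol %) catalyses opening of cheap glycidyl methyl ether at its CH2 terminus to give rac-1-methoxy-3-[4-(triisopropylsilyloxy)phenyl]propan-2-ol F4.
- Dess–Martin oxidation gives the benzyl ketone 1-methoxy-3-[4-(triisopropylsilyloxy)phenyl]propan-2-one F5.
- Regitz diazo transfer (p-ABSA, DBU, MeCN) at the activated benzylic CH2 gives the diazoketone 1-diazo-3-methoxy-1-[4-(triisopropylsilyloxy)phenyl]propan-2-one F6.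
- Rh2(OAc)4 (1 mol %) in CH2Cl2/MeOH inserts the carbenoid into the O–H bond of methanol to give 5.

**Step 6.** Over-bromination, ring bromination, or slow enolisation of the diketone may occur. The fallback sets out from 8 and rejoins at 9. Soft enolisation (TMSOTf, Et3N, CH2Cl2, 0 °C) gives the 2-silyloxy enone 1-[4-(triisopropylsilyloxy)phenyl]-2-(trimethylsilyloxy)prop-2-en-1-one F7. This is a pre-formed, single-site nucleophile. It takes up exactly one Br from NBS (THF, −78 °C) under neutral conditions and gives 9 without acid, copper or HBr.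

## Further compounds

F1 | step 7 | (E)-{[1,3-dimethoxy-1-(4-(triisopropylsilyloxy)phenyl)prop-1-en-2-yl]oxy}trimethylsilane | COC/C(O[Si](C)(C)C)=C(\OC)c1ccc(O[Si](C(C)C)(C(C)C)C(C)C)cc1
F2 | step 7 | (2R,3R)-2-(bromomethyl)-3,5-dimethoxy-1,3-bis[4-(triisopropylsilyloxy)phenyl]-2-(trimethylsilyloxy)pentane-1,4-dione | O=C(c1ccc(O[Si](C(C)C)(C(C)C)C(C)C)cc1)[C@@](O[Si](C)(C)C)(CBr)[C@](OC)(c1ccc(O[Si](C(C)C)(C(C)C)C(C)C)cc1)C(=O)COC
F3 | step 3 | 4-(triisopropylsilyloxy)phenylmagnesium bromide | CC(C)[Si](Oc1ccc([Mg]Br)cc1)(C(C)C)C(C)C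
F4 | step 3 | rac-1-methoxy-3-[4-(triisopropylsilyloxy)phenyl]propan-2-ol | COCC(O)Cc1ccc(O[Si](C(C)C)(C(C)C)C(C)C)cc1
F5 | step 3 | 1-methoxy-3-[4-(triisopropylsilyloxy)phenyl]propan-2-one | COCC(=O)Cc1ccc(O[Si](C(C)C)(C(C)C)C(C)C)cc1
F6 | step 3 | 1-diazo-3-methoxy-1-[4-(triisopropylsilyloxy)phenyl]propan-2-one | COCC(=O)C(=[N+]=[N-])c1ccc(O[Si](C(C)C)(C(C)C)C(C)C)cc1
F7 | step 6 | 1-[4-(triisopropylsilyloxy)phenyl]-2-(trimethylsilyloxy)prop-2-en-1-one | C=C(O[Si](C)(C)C)C(=O)c1ccc(O[Si](C(C)C)(C(C)C)C(C)C)cc1
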